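The route rests on cutting ring B, the nine-membered carbocycle, at C2–C3: the one ring B bond whose neighbours, cyclobutane carbon C1 and the oxygen-bearing quaternary chroman carbon C4, are both configurationally complete. A single ring-closing olefin metathesis forges this bond as a Z alkene and closes ring B without creating or disturbing a stereocentre. Its substrate is a diene ketone: a MOM-protected 2-methyl-2-vinyl-4-phenylchroman joined through a CH2CH2 chain and the C8 ketone to a trans-3,3-dimethyl-2-vinylcyclobutane; C8 stays a ketone so that no third alkene competes. The cyclobutane half is made from levoglucosenone, the chroman half from 5,7-dihydroxycoumarin.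

Key step: step 15

Remark on the chemistry: caryophyllane numbering is used, with C8 the ring carbon that carries the exocyclic CH2 (C15) and C1' the benzylic carbon; commercial levoglucosenone is taken as the (1S,5R) enantiomer.

Step 1
Reactants: 1 levoglucosenone; 2 isobutylene (2-methylpropene)
Product: 3 head-to-tail photoadduct (6,8-dioxabicyclo[3.2.1]octan-4-one with a 3,3-dimethylcyclobutane cis-fused at C2–C3 on the face opposite the O6–C7 bridge; CMe2 on C2)
Conditions: hν (350 nm), 2 (about 15 equiv, condensed), CH2Cl2, −40 °C; then basic Al2O3, 23 °C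
Reagents that add atoms: none
Why: Enone–alkene [2+2] photocycloaddition: the triplet enone joins its α-carbon to the CH2 terminus and its β-carbon (future C1) to CMe2 (the head-to-tail orientation usual for electron-rich 1,1-dialkylalkenes), both bonds form on the convex face away from the anhydro bridge, and alumina equilibrates any trans-fused isomer to the cis fusion, which fixes the future C9 for good and C1 provisionally.

Step 2
Reactants: 3 photoadduct
Product: 4 [(1R,4S,5R)-6,6-dimethyl-2-oxo-3-oxabicyclo[3.2.0]heptan-4-yl]methyl formate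
Conditions: mCPBA, CH2Cl2, 0 to 23 °C
Reagents that add atoms: 3-chloroperbenzoic acid, O=C(OO)c1cccc(Cl)c1
Why: Baeyer–Villiger oxidation in which the doubly oxygenated acetal carbon migrates in preference to the cyclobutyl carbon, after which the acyloxy acetal collapses to the γ-lactone with the primary oxygen left as a formate; no stereocentre is touched.

Step 3
Reactants: 4 formate lactone
Product: 6 cis lactol acid (1R,5R)-4-hydroxy-6,6-dimethyl-3-oxabicyclo[3.2.0]heptan-2-one, via dihydroxy carboxylate 5 (not isolated)
Conditions: LiOH, THF/H2O, 0 to 23 °C; NaH2PO4 to pH 7, NaIO4, 0 °C; then HCl to pH 3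
Reagents that add atoms: lithium hydroxide, [Li+].[OH-]
Why: Saponification frees the 1,2-diol as its carboxylate salt (no relactonisation at pH 7) and periodate glycol cleavage excises the CH2OH carbon, turning the carbinol carbon into the future C2 aldehyde, which the cis carboxylic acid traps as a lactol on acidification.

Step 4
Reactants: 6 cis lactol acid
Product: 7 (1R,2S)-2-formyl-3,3-dimethylcyclobutane-1-carboxylic acid (trans)
Conditions: K2CO3, MeOH, 23 °C; then 1 M HCl
Reagents that add atoms: none
Why: Base-mediated epimerisation through the aldehyde enolate: only the formyl-bearing carbon (future C1) can enolise because its neighbour carries a carboxylate, so the ring-opened cis compound drains to the less crowded trans isomer; C1 is inverted while C9 keeps the configuration set in step 1, which gives the cyclobutane of the ent-caryophyllane series.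

Step 5
Reactants: 7 trans formyl acid
Product: 8 (1R,2S)-2-ethenyl-3,3-dimethylcyclobutane-1-carboxylic acid
Conditions: Ph3PCH3Br, KOtBu (excess), THF, 0 to 23 °C; aq. citric acid
Reagents that add atoms: methyltriphenylphosphonium bromide, C[P+](c1ccccc1)(c1ccccc1)c1ccccc1.[Br-]
Why: Wittig methylenation of the aldehyde with the carboxylate as a spectator; the trans arrangement is already the thermodynamic one, so transient enolisation is harmless.

Step 6
Reactants: 8 vinyl acid
Product: 9 (1R,2S)-2-ethenyl-N-methoxy-N,3,3-trimethylcyclobutane-1-carboxamide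
Conditions: MeNHOMe·HCl, EDC·HCl, HOBt, i-Pr2NEt, CH2Cl2, 23 °C
Reagents that add atoms: N,O-dimethylhydroxylamine hydrochloride, CNOC.Cl
Why: Carbodiimide-mediated amide coupling gives the Weinreb amide needed for clean single acylation in step 13.

Step 7
Reactants: 10 5,7-dihydroxycoumarin
Product: 11 5,7-bis(methoxymethoxy)coumarin
Conditions: MOMCl, i-Pr2NEt, DMF, 0 to 23 °C
Reagents that add atoms: chloromethyl methyl ether, COCCl
Why: Williamson-type O-alkylation of both phenols; the acetal ethers survive the later basic and organometallic steps and come off under mild acid at the end.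

Step 8
Reactants: 11 bis-MOM coumarin; 12 phenylboronic acid
Product: 13 (4S)-5,7-bis(methoxymethoxy)-4-phenylchroman-2-one
Conditions: Rh(acac)(C2H4)2 (3 mol %), (S)-SEGPHOS, 1,4-dioxane/H2O 10:1, 60 °C
Reagents that add atoms: none
Why: Rh-catalysed asymmetric 1,4-addition of an arylboronic acid (Hayashi–Miyaura reaction): the phenylrhodium species inserts the lactone C3=C4 bond on the face set by the bisphosphine, and the (S)-ligand is expected, by analogy with simpler coumarins, to give the 4S lactone and so C1'.

Step 9
Reactants: 13 phenyl lactone; 14 phenyl vinyl sulfone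
Product: 16 (3R,4S)-5,7-bis(methoxymethoxy)-4-phenyl-3-[2-(phenylsulfonyl)ethyl]chroman-2-one, via lithium enolate 15 (not isolated)
Conditions: LiN(SiMe3)2, THF, −78 °C; then 14, −78 °C; AcOH quench
Reagents that add atoms: none
Why: Michael addition of the lactone enolate to the vinyl sulfone; the C4 phenyl group sits pseudoaxial (peri strain with the neighbouring MOM ether) and shields one face, so the chain enters trans to it and sets C5.

Step 10
Reactants: 16 sulfone lactone
Product: 18 (3R,4S)-2-methoxy-2-methyl-5,7-bis(methoxymethoxy)-4-phenyl-3-[2-(phenylsulfonyl)ethyl]chroman (C2 epimers), via exocyclic enol ether 17 (not isolated)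
Conditions: Cp2TiMe2, toluene, 70 °C, dark; then MeOH, PPTS (cat.), 0 °C
Reagents that add atoms: dimethyltitanocene, C[Ti](C)(C1C=CC=C1)C1C=CC=C1; methanol, CO
Why: Petasis methylenation converts the lactone carbonyl into the exocyclic enol ether without enolising C3, and acid-catalysed Markovnikov addition of methanol gives the mixed methyl ketal that carries the future C4 methyl group.

Step 11
Reactants: 18 methyl ketal; 19 ethynyltrimethylsilane
Product: 21 (2R,3R,4S)-2-ethynyl-2-methyl-5,7-bis(methoxymethoxy)-4-phenyl-3-[2-(phenylsulfonyl)ethyl]chroman, via silylalkyne 20 (not isolated)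
Conditions: 19, n-BuLi, then Me2AlCl, toluene, −78 to 0 °C; 18 in CH2Cl2, −40 to 0 °C; aq. Rochelle salt; then K2CO3, MeOH, 23 °C
Reagents that add atoms: none
Why: Substitution of a cyclic ketal by an alkynylalane via the 2-methylchromenylium (oxocarbenium) ion: the C5 chain and the C1' phenyl are pseudoaxial (allylic strain with the 2-methyl group and the peri MOM ether), so the slim alkynyl group is delivered in a chair-like transition state anti to the adjacent chain, setting C4 with the alkyne trans to the chain and cis to phenyl; methanolysis then removes the silyl group.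

Step 12
Reactants: 21 terminal alkyne
Product: 22 (2S,3R,4S)-2-ethenyl-2-methyl-5,7-bis(methoxymethoxy)-4-phenyl-3-[2-(phenylsulfonyl)ethyl]chroman
Conditions: H2 (1 atm), Pd/CaCO3 poisoned with Pb(OAc)2, quinoline, EtOAc, 23 °C
Reagents that add atoms: none
Why: Semihydrogenation of the terminal alkyne over the lead-poisoned palladium catalyst (Lindlar reduction) stops at the vinyl group, and quinoline also suppresses hydrogenolysis of the propargylic and allylic C–O bond.

Step 13
Reactants: 22 vinyl chroman sulfone; 9 Weinreb amide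
Product: 24 β-keto sulfone (C7 epimers), via lithio sulfone 23 (not isolated)
Conditions: n-BuLi, THF, −78 °C; then 9, −78 to −20 °C; H2O
Reagents that add atoms: none
Why: The α-sulfonyl carbanion acylates the Weinreb amide (C7–C8 bond), the chelated tetrahedral adduct preventing over-addition and proton transfer from the product; the new C7 centre is inconsequential.

Step 14
Reactants: 24 β-keto sulfone
Product: 25 diene ketone 1-[(1R,2S)-2-ethenyl-3,3-dimethylcyclobutyl]-3-[(2S,3R,4S)-2-ethenyl-2-methyl-5,7-bis(methoxymethoxy)-4-phenylchroman-3-yl]propan-1-one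
Conditions: SmI2, THF/MeOH, −78 °C
Reagents that add atoms: none
Why: Reductive desulfonylation of the β-keto sulfone by electron transfer from SmI2 gives the samarium enolate of the C8 ketone, which methanol protonates at C7; vinyl groups, MOM ethers and C9 are untouched.

Step 15
Reactants: 25 diene ketone
Product: 26 Z-cyclononenone (ring B closed, C2=C3 Z, C8 ketone, bis-MOM ether; 1S,4S,5R,9R,1'S)
Conditions: RuCl2(H2IMes)(PCy3)(=CHPh) (second-generation Grubbs catalyst, 15 mol % in portions), toluene (0.5 mM), 80 °C, argon sparge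
Reagents that add atoms: none
Why: The ruthenium benzylidene first exchanges onto the less encumbered cyclobutyl vinyl group (C2), the resulting alkylidene adds across the C4 vinyl group to a ruthenacyclobutane, and cycloreversion expels ethylene and leaves the C2=C3 double bond. The closest known reaction type is ring-closing metathesis of 1,ω-dienes to medium-sized carbocycles. Ring B closes as a nine-membered ring with the new alkene endocyclic, and the ring size allows only the Z geometry. No stereocentre is created; C1, C4, C5, C9 and C1' pass through unchanged. The step needs cyclisation to win over oligomerisation by cross-metathesis and over any other ring closure: high dilution and ethylene removal serve the first, and the second is excluded because C8 is a ketone and the two vinyl groups are the only alkenes. The trans arrangement of the arms on the chroman (C4 vinyl, C5 chain) and on the cyclobutane (C1 vinyl, C9 acyl) holds the two vinyl groups within reach of each other.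

Step 16
Reactants: 26 Z-cyclononenone
Product: 27 saturated ring B ketone (bis-MOM ether)
Conditions: H2 (1 atm), [Ir(cod)(PCy3)(py)]PF6 (10 mol %), CH2Cl2, 23 °C
Reagents that add atoms: none
Why: Homogeneous iridium-catalysed hydrogenation saturates the hindered Z alkene, the only C=C present, without hydrogenolysis of the allylic C4–O bond and without reducing the ketone.

Step 17
Reactants: 27 saturated ketone
Product: 28 aryl dibromide (Br at both free positions of the oxygenated ring)
Conditions: NBS (2.1 equiv), CH2Cl2, −20 to 0 °C, dark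
Reagents that add atoms: N-bromosuccinimide, O=C1CCC(=O)N1Br
Why: Electrophilic aromatic bromination fills the two remaining positions of the tri-oxygenated ring, which are far more reactive than the phenyl ring or the ketone α-positions.

Step 18
Reactants: 28 dibromo ketone
Product: 29 dibromo C8-methylidene compound
Conditions: Ph3PCH3Br, KOtBu, toluene, 23 to 60 °C
Reagents that add atoms: methyltriphenylphosphonium bromide, C[P+](c1ccccc1)(c1ccccc1)c1ccccc1.[Br-]
Why: Wittig methylenation of the C8 ketone installs the exocyclic CH2; C9 already has the trans ring fusion expected to be favoured at equilibrium, so reversible enolisation by the ylide should not erode it.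

Step 19
Reactants: 29 dibromide
Product: 31 bis-MOM dialdehyde, via dilithio arene 30 (not isolated)
Conditions: t-BuLi (4.4 equiv), THF, −78 °C; then DMF, −78 to 0 °C; H2O
Reagents that add atoms: N,N-dimethylformamide, CN(C)C=O
Why: Twofold bromine–lithium exchange (each aryllithium flanked by coordinating oxygens) followed by formylation with DMF (Bouveault aldehyde synthesis); the isolated alkene and the benzylic C–H are inert at −78 °C.

Step 20
Reactants: 31 bis-MOM dialdehyde
Product: 32 target CNP0253700.1
Conditions: HCl (0.5 M) in MeOH/THF, 23 °C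
Reagents that add atoms: none
Why: Acid-catalysed acetal exchange with methanol removes both MOM groups, each ortho to a formyl group whose hydrogen bond to the freed phenol drives the cleavage, at an acidity too low to protonate the 1,1-disubstituted alkene.

Compound list
1 | levoglucosenone, (1S,5R)-6,8-dioxabicyclo[3.2.1]oct-2-en-4-one | O=C1C=C[C@H]2CO[C@@H]1O2 | starting material
2 | isobutylene (2-methylpropene) | C=C(C)C | starting material
3 | head-to-tail cis-fused photoadduct of 1 and 2, cyclobutane anti to the anhydro bridge | O=C1[C@@H]3CC(C)(C)[C@@H]3[C@H]2CO[C@@H]1O2 | intermediate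
4 | [(1R,4S,5R)-6,6-dimethyl-2-oxo-3-oxabicyclo[3.2.0]heptan-4-yl]methyl formate | O=C1O[C@H](COC=O)[C@@H]2[C@H]1CC2(C)C | intermediate
5 | lithium (1R,2R)-2-[(1S)-1,2-dihydroxyethyl]-3,3-dimethylcyclobutane-1-carboxylate | OC[C@@H](O)[C@@H]1[C@H](C(=O)[O-])CC1(C)C.[Li+] | intermediate (not isolated)
6 | (1R,5R)-4-hydroxy-6,6-dimethyl-3-oxabicyclo[3.2.0]heptan-2-one (lactol of the cis formyl acid, anomers) | O=C1OC(O)[C@@H]2[C@H]1CC2(C)C | intermediate
7 | (1R,2S)-2-formyl-3,3-dimethylcyclobutane-1-carboxylic acid | O=C[C@H]1[C@H](C(=O)O)CC1(C)C | intermediate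
8 | (1R,2S)-2-ethenyl-3,3-dimethylcyclobutane-1-carboxylic acid | C=C[C@H]1[C@H](C(=O)O)CC1(C)C | intermediate
9 | (1R,2S)-2-ethenyl-N-methoxy-N,3,3-trimethylcyclobutane-1-carboxamide | C=C[C@H]1[C@H](C(=O)N(C)OC)CC1(C)C | intermediate
10 | 5,7-dihydroxycoumarin | O=C1C=Cc2c(O)cc(O)cc2O1 | starting material
11 | 5,7-bis(methoxymethoxy)coumarin | O=C1C=Cc2c(OCOC)cc(OCOC)cc2O1 | intermediate
12 | phenylboronic acid | OB(O)c1ccccc1 | starting material
13 | (4S)-5,7-bis(methoxymethoxy)-4-phenylchroman-2-one | O=C1C[C@@H](c3ccccc3)c2c(OCOC)cc(OCOC)cc2O1 | intermediate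
14 | phenyl vinyl sulfone | C=CS(=O)(=O)c1ccccc1 | starting material
15 | lithium enolate of 13 | [Li]OC1=C[C@@H](c3ccccc3)c2c(OCOC)cc(OCOC)cc2O1 | intermediate (not isolated)
16 | (3R,4S)-5,7-bis(methoxymethoxy)-4-phenyl-3-[2-(phenylsulfonyl)ethyl]chroman-2-one | O=C1[C@H](CCS(=O)(=O)c4ccccc4)[C@@H](c3ccccc3)c2c(OCOC)cc(OCOC)cc2O1 | intermediate
17 | (3R,4S)-2-methylidene-5,7-bis(methoxymethoxy)-4-phenyl-3-[2-(phenylsulfonyl)ethyl]chroman | C=C1[C@H](CCS(=O)(=O)c4ccccc4)[C@@H](c3ccccc3)c2c(OCOC)cc(OCOC)cc2O1 | intermediate (not isolated)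
18 | (3R,4S)-2-methoxy-2-methyl-5,7-bis(methoxymethoxy)-4-phenyl-3-[2-(phenylsulfonyl)ethyl]chroman, C2 epimers | COC1(C)[C@H](CCS(=O)(=O)c4ccccc4)[C@@H](c3ccccc3)c2c(OCOC)cc(OCOC)cc2O1 | intermediate
19 | ethynyltrimethylsilane | C#C[Si](C)(C)C | starting material
20 | (2R,3R,4S)-2-methyl-5,7-bis(methoxymethoxy)-4-phenyl-3-[2-(phenylsulfonyl)ethyl]-2-[(trimethylsilyl)ethynyl]chroman | O=S(=O)(CC[C@@H]1[C@@H](c3ccccc3)c3c(OCOC)cc(OCOC)cc3O[C@@]1(C)C#C[Si](C)(C)C)c1ccccc1 | intermediate (not isolated)
21 | (2R,3R,4S)-2-ethynyl-2-methyl-5,7-bis(methoxymethoxy)-4-phenyl-3-[2-(phenylsulfonyl)ethyl]chroman | O=S(=O)(CC[C@@H]1[C@@H](c3ccccc3)c3c(OCOC)cc(OCOC)cc3O[C@@]1(C)C#C)c1ccccc1 | intermediate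
22 | (2S,3R,4S)-2-ethenyl-2-methyl-5,7-bis(methoxymethoxy)-4-phenyl-3-[2-(phenylsulfonyl)ethyl]chroman | O=S(=O)(CC[C@@H]1[C@@H](c3ccccc3)c3c(OCOC)cc(OCOC)cc3O[C@@]1(C)C=C)c1ccccc1 | intermediate
23 | α-lithio sulfone of 22 (lithium at C7) | [Li]C(C[C@@H]1[C@@H](c3ccccc3)c3c(OCOC)cc(OCOC)cc3O[C@@]1(C)C=C)S(=O)(=O)c1ccccc1 | intermediate (not isolated)
24 | β-keto sulfone: 25 bearing PhSO2 at C7 (C7 epimers) | C=C[C@H]2[C@H](C(=O)C(C[C@@H]1[C@@H](c3ccccc3)c3c(OCOC)cc(OCOC)cc3O[C@@]1(C)C=C)S(=O)(=O)c1ccccc1)CC2(C)C | intermediate
25 | diene ketone, 1-[(1R,2S)-2-ethenyl-3,3-dimethylcyclobutyl]-3-[(2S,3R,4S)-2-ethenyl-2-methyl-5,7-bis(methoxymethoxy)-4-phenylchroman-3-yl]propan-1-one | C=C[C@H]2[C@H](C(=O)CC[C@@H]1[C@@H](c3ccccc3)c3c(OCOC)cc(OCOC)cc3O[C@@]1(C)C=C)CC2(C)C | intermediate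
26 | Z-C2=C3 cyclononenone with C8 ketone, bis-MOM ether (1S,4S,5R,9R,1'S) | O=C1CC[C@@H]2[C@@H](c3ccccc3)c3c(OCOC)cc(OCOC)cc3O[C@@]2(C)/C=C\[C@H]2[C@H]1CC2(C)C | intermediate
27 | saturated ring B C8 ketone, bis-MOM ether | O=C1CC[C@@H]2[C@@H](c3ccccc3)c3c(OCOC)cc(OCOC)cc3O[C@@]2(C)CC[C@H]2[C@H]1CC2(C)C | intermediate
28 | dibromo C8 ketone, bis-MOM ether | O=C1CC[C@@H]2[C@@H](c3ccccc3)c3c(OCOC)c(Br)c(OCOC)c(Br)c3O[C@@]2(C)CC[C@H]2[C@H]1CC2(C)C | intermediate
29 | dibromo C8-methylidene compound, bis-MOM ether | C=C1CC[C@@H]2[C@@H](c3ccccc3)c3c(OCOC)c(Br)c(OCOC)c(Br)c3O[C@@]2(C)CC[C@H]2[C@H]1CC2(C)C | intermediate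
30 | dilithio arene from 29 | C=C1CC[C@@H]2[C@@H](c3ccccc3)c3c(OCOC)c([Li])c(OCOC)c([Li])c3O[C@@]2(C)CC[C@H]2[C@H]1CC2(C)C | intermediate (not isolated)
31 | bis-MOM ether of the target dialdehyde | C=C1CC[C@@H]2[C@@H](c3ccccc3)c3c(OCOC)c(C=O)c(OCOC)c(C=O)c3O[C@@]2(C)CC[C@H]2[C@H]1CC2(C)C | intermediate
32 | CNP0253700.1 (1S,4S,5R,9R,1'S) | C=C1CC[C@@H]2[C@@H](c3ccccc3)c3c(O)c(C=O)c(O)c(C=O)c3O[C@@]2(C)CC[C@H]2[C@H]1CC2(C)C | target

Total steps: 20. Longest linear sequence: 14 steps (10 to 32 through steps 7–20; the branch from 1 through steps 1–6 and 13–20 is equally long).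

Steps most likely to fail

Step 15. Both vinyl groups are hindered, so catalyst loading may be slow and intermolecular metathesis or catalyst decay may overtake the nine-membered closure. The fallback is relay ring-closing metathesis, which changes how the metal reaches the hindered site. It sets out from aldehyde 7: Wittig reaction with the ylide of (hex-5-en-1-yl)triphenylphosphonium bromide gives the (1R,2S)-2-[(Z)-hepta-1,6-dienyl] acid F1. Amide coupling as in step 6 gives its Weinreb amide F2. Acylation of lithio sulfone 23 as in step 13 gives the keto sulfone F3, and SmI2 desulfonylation as in step 14 gives the relay triene ketone F4. With the same ruthenium catalyst, the metal loads at the unhindered terminal alkene of F4, expels cyclopentene and is thereby delivered to C2 as the alkylidene. This closes onto the C4 vinyl group, and the route is rejoined at 26.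

Step 11. The alkynyl group may enter the oxocarbenium ion with poor or reversed facial selectivity (syn to the C5 chain), or the ion may lose a proton to an enol ether. The fallback reverses the order in which the two C4 substituents arrive, so that methyl, not alkynyl, is the group that enters last. It sets out from lactone 16: addition of LiC≡CSiMe3 (from 19 and n-BuLi, THF, −78 °C) gives the 2-alkynyl hemiketal F5, in equilibrium with its ynone phenol. AlMe3 in CH2Cl2 (−78 to 0 °C) then methylates the alkynyl-stabilised oxocarbenium ion to give 20, and K2CO3/MeOH rejoins the route at 21.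

Step 1. The excited α-alkoxy ketone may fragment by α-cleavage, or head-to-tail regioselectivity may be low on the crowded β-carbon. The fallback moves the Baeyer–Villiger oxidation ahead of the cycloaddition, so that a butenolide is the chromophore. It sets out from 1: oxidation with peracetic acid and hydrolysis of the formate give (S)-5-(hydroxymethyl)furan-2(5H)-one F6, and pivaloyl chloride/pyridine gives its pivalate F7. Acetone-sensitised [2+2] photocycloaddition with 2, anti to the C5 substituent, gives the head-to-tail adduct pivalate F8 after separation from its syn diastereomer. NaOH then NaIO4, as in step 3, rejoins the route at 6.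

Further compounds
F1 | step 15 | (1R,2S)-2-[(1Z)-hepta-1,6-dien-1-yl]-3,3-dimethylcyclobutane-1-carboxylic acid | C=CCCC/C=C\[C@H]1[C@H](C(=O)O)CC1(C)C
F2 | step 15 | (1R,2S)-2-[(1Z)-hepta-1,6-dien-1-yl]-N-methoxy-N,3,3-trimethylcyclobutane-1-carboxamide | C=CCCC/C=C\[C@H]1[C@H](C(=O)N(C)OC)CC1(C)C
F3 | step 15 | relay β-keto sulfone (F4 bearing PhSO2 at C7, C7 epimers) | C=CCCC/C=C\[C@H]2[C@H](C(=O)C(C[C@@H]1[C@@H](c3ccccc3)c3c(OCOC)cc(OCOC)cc3O[C@@]1(C)C=C)S(=O)(=O)c1ccccc1)CC2(C)C
F4 | step 15 | relay triene ketone (25 with the cyclobutyl vinyl group extended to (Z)-hepta-1,6-dienyl) | C=CCCC/C=C\[C@H]2[C@H](C(=O)CC[C@@H]1[C@@H](c3ccccc3)c3c(OCOC)cc(OCOC)cc3O[C@@]1(C)C=C)CC2(C)C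
F5 | step 11 | (3R,4S)-2-hydroxy-5,7-bis(methoxymethoxy)-4-phenyl-3-[2-(phenylsulfonyl)ethyl]-2-[(trimethylsilyl)ethynyl]chroman, C2 epimers | OC1(C#C[Si](C)(C)C)[C@H](CCS(=O)(=O)c4ccccc4)[C@@H](c3ccccc3)c2c(OCOC)cc(OCOC)cc2O1
F6 | step 1 | (S)-5-(hydroxymethyl)furan-2(5H)-one | O=C1C=C[C@@H](CO)O1
F7 | step 1 | [(2S)-5-oxo-2,5-dihydrofuran-2-yl]methyl pivalate | O=C1C=C[C@@H](COC(=O)C(C)(C)C)O1
F8 | step 1 | [(1R,4S,5R)-6,6-dimethyl-2-oxo-3-oxabicyclo[3.2.0]heptan-4-yl]methyl pivalate | O=C1O[C@H](COC(=O)C(C)(C)C)[C@@H]2[C@H]1CC2(C)C
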